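**Strategy**

- Cuts: after removal of three silyl ethers, ring C is cut at O1–C2 and C2–C3 (C2 from an amide acetal), at C3–C4 (benzyl nucleophile plus aldehyde) and at C4–C4a (ortho-formylation). Ring A is then cut at C8–C8a, C6–C7 and C4a–C8a into a 3-methoxy-2-alkylcyclobutenone and a prenyl-substituted siloxyalkyne.
- The cyclobutenone goes back to dichloroketene and a methoxy ynol ether, which is cut at its propargylic C–C bond into methoxyacetylide and (R)-2-isopropyloxirane.
- Enabling feature: ring A (C4a, C5, C6, C7, C8, C8a) is a phloroglucinol nucleus whose three oxygens differ (C5–OMe, C7–OH, C8a–O1) and alternate with three carbon substituents, C4a being the only ring carbon without oxygen or alkyl. A cyclobutenone/siloxyalkyne benzannulation gives exactly this pattern: free OH at C8a with C–H at C4a beside it, siloxy at C7, methoxy at C5.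
- Forward order: ring A is built first from acyclic pieces through transient four-membered rings, ring B is bought and attached as a benzyl nucleophile, ring C is closed last at O1–C2.
- Stereochemistry: the single (S) carbinol centre comes from L-valine (chloro acid with retention, epoxide closure with inversion); the epoxide is opened at CH2, so the centre is never a reaction site again.

Key step: step 10

Remark: isoflavone numbering (O1, C2, C3, C4, C4a, C5 to C8, C8a; ring B primed) is used for the ring A carbons of all precursors; "prenyl" means 3-methylbut-2-en-1-yl.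

**Route**

Step 1
Reactants: 1 L-valine
Product: 2 (S)-2-chloro-3-methylbutanoic acid
Conditions: NaNO2, 5 M HCl, 0 °C to rt
Reagents that add atoms: hydrochloric acid, Cl
Why: Diazotisation of an α-amino acid in hydrochloric acid is a standard route to the α-chloro acid and proceeds with net retention through participation of the neighbouring carboxylate (two successive inversions), so the (S) configuration of 1 is kept in 2.

Step 2
Reactants: 2 (S)-2-chloro-3-methylbutanoic acid
Product: 3 (S)-2-chloro-3-methylbutan-1-ol
Conditions: LiAlH4, Et2O, 0 °C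
Reagents that add atoms: none
Why: Hydride reduction of the carboxylic acid to the primary alcohol with LiAlH4 at low temperature leaves the secondary C–Cl bond and its configuration intact.

Step 3
Reactants: 3 (S)-2-chloro-3-methylbutan-1-ol
Product: 4 (R)-2-isopropyloxirane
Conditions: KOH, H2O, 0 °C to rt, product distilled into a cold trap as it forms
Reagents that add atoms: none
Why: Intramolecular Williamson etherification (3-exo-tet) in which the alkoxide displaces chloride at C2 with inversion, turning the (S) chlorohydrin into the (R) epoxide, which leaves the basic medium by distillation.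

Step 4
Reactants: 5 chloroacetaldehyde dimethyl acetal; 4 (R)-2-isopropyloxirane
Product: 7 (S)-1-methoxy-5-methylhex-1-yn-4-ol, via sodium methoxyacetylide 6 (not isolated)
Conditions: NaNH2 (3 equiv), liq. NH3, −33 °C; NH3 replaced by THF/DMSO; 4, 0 °C to rt; aq. NH4Cl (kept basic)
Reagents that add atoms: none
Why: Two eliminations and one deprotonation by NaNH2 convert the chloroacetal into the sodium alkoxyacetylide (the classical alkoxyalkyne preparation with alkylation in the same flask), which opens the monosubstituted epoxide by SN2 attack at its CH2 group, so the oxygen-bearing centre is not involved and is (S) in 7 only because the CIP priorities change.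

Step 5
Reactants: 7 (S)-1-methoxy-5-methylhex-1-yn-4-ol
Product: 8 (S)-4-(tert-butyldimethylsilyloxy)-1-methoxy-5-methylhex-1-yne
Conditions: TBSCl, imidazole, DMAP (cat.), DMF, rt to 40 °C
Reagents that add atoms: tert-butyldimethylsilyl chloride, CC(C)(C)[Si](C)(C)Cl
Why: Standard imidazole-mediated silylation of a secondary alcohol, run in a basic medium that the acid-labile ynol ether tolerates.

Step 6
Reactants: 8 (S)-4-(tert-butyldimethylsilyloxy)-1-methoxy-5-methylhex-1-yne; 9 trichloroacetyl chloride
Product: 11 4,4-dichloro-3-methoxy-2-[(S)-2-(tert-butyldimethylsilyloxy)-3-methylbutyl]cyclobut-2-en-1-one, via dichloroketene 10 (not isolated)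
Conditions: Zn-Cu couple, Et2O/DME, slow addition of 9, 0 °C to rt
Reagents that add atoms: none
Why: Dichloroketene generated by zinc dechlorination adds [2+2] to electron-rich alkynes with its electrophilic carbonyl carbon bonding to the nucleophilic alkyl-bearing carbon of the ynol ether, which gives the 3-methoxy-2-alkyl regioisomer, while DME ties up the ZnCl2 that would otherwise attack the ynol ether.

Step 7
Reactants: 11 4,4-dichloro-3-methoxy-2-[(S)-2-(tert-butyldimethylsilyloxy)-3-methylbutyl]cyclobut-2-en-1-one
Product: 12 3-methoxy-2-[(S)-2-(tert-butyldimethylsilyloxy)-3-methylbutyl]cyclobut-2-en-1-one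
Conditions: Zn dust, TMEDA, AcOH, MeOH, 0 °C to rt
Reagents that add atoms: none
Why: Zinc reduction in amine-buffered acetic acid removes both chlorines alpha to the carbonyl (the standard dechlorination of dichloroketene adducts), and methanol is the solvent so that any alkoxy exchange at the vinylogous ester is degenerate.

Step 8
Reactants: 13 prenyl bromide; 14 ethynylmagnesium bromide
Product: 15 5-methylhex-4-en-1-yne
Conditions: CuCl (5 mol %), THF, 0 °C to 50 °C; fractional distillation
Reagents that add atoms: none
Why: CuCl-catalysed coupling of an alkynyl Grignard reagent with an allylic bromide should give the skipped enyne mainly by attack at the primary carbon, and the lower-boiling branched isomer from attack at the tertiary terminus is removed by distillation.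

Step 9
Reactants: 15 5-methylhex-4-en-1-yne
Product: 18 triisopropyl[(5-methylhex-4-en-1-yn-1-yl)oxy]silane, via lithium acetylide 16 (not isolated), via lithium ynolate 17 (not isolated)
Conditions: LiN(SiMe3)2 (2 equiv), t-BuOOH, THF, −78 to 0 °C; then TIPSOTf, −78 °C to rt
Reagents that add atoms: tert-butyl hydroperoxide (used as its lithium salt), CC(C)(C)OO; triisopropylsilyl trifluoromethanesulfonate, CC(C)[Si](OS(=O)(=O)C(F)(F)F)(C(C)C)C(C)C
Why: Oxidation of a lithium acetylide at carbon by lithium tert-butyl peroxide is the established route to lithium ynolates, which the bulky silyl triflate traps on oxygen at low temperature, and the isolated trisubstituted alkene is inert to this nucleophilic peroxide.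

Step 10
Reactants: 12 3-methoxy-2-[(S)-2-(tert-butyldimethylsilyloxy)-3-methylbutyl]cyclobut-2-en-1-one; 18 triisopropyl[(5-methylhex-4-en-1-yn-1-yl)oxy]silane
Product: 23 4-[(S)-2-(tert-butyldimethylsilyloxy)-3-methylbutyl]-5-methoxy-2-prenyl-3-(triisopropylsilyloxy)phenol, via vinylketene 19 (not isolated), via vinylcyclobutenone 20 (not isolated), via dienylketene 21 (not isolated), via cyclohexadienone 22 (not isolated)
Conditions: 18 (1.3 equiv), degassed toluene, sealed tube, 80 °C then 110 °C
Reagents that add atoms: none
Why: Heating opens 12 by 4π electrocyclic cleavage of its C1–C4 bond to vinylketene 19, whose ketene C=C adds [2+2] to the siloxyalkyne to give vinylcyclobutenone 20; a second 4π opening gives dienylketene 21, a thermal disrotatory 6π electrocyclisation joins the ketene carbon to the CH2 terminus to give cyclohexadienone 22, and enolisation should deliver phenol 23. The closest known reaction type is the Danheiser benzannulation of cyclobutenones with 1-siloxyalkynes to resorcinol monosilyl ethers, applied here to a 3-methoxy-2-alkylcyclobutenone. Ring A is closed by the 6π electrocyclisation (the transient four-membered ring is closed by the ketene–alkyne [2+2] and opened again), so that C8–C8a, C6–C7 and C4a–C8a are the bonds formed. No stereocentre is created in the product: the quaternary carbon of 20 disappears on ring opening and the side-chain carbinol centre is a spectator. The one selectivity needed is the regiochemistry of the [2+2], secured by the polarisation of the siloxyalkyne, whose prenyl-bearing carbon is nucleophilic and bonds to the electrophilic ketene carbonyl carbon, which places prenyl between the new OH and OTIPS and the side chain between OTIPS and OMe. The unsubstituted C4 of 12 puts the only aromatic C–H ortho to the free OH, and the neutral thermal conditions leave the prenyl alkene and both silyl ethers untouched.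

Step 11
Reactants: 23 4-[(S)-2-(tert-butyldimethylsilyloxy)-3-methylbutyl]-5-methoxy-2-prenyl-3-(triisopropylsilyloxy)phenol
Product: 25 3-[(S)-2-(tert-butyldimethylsilyloxy)-3-methylbutyl]-6-hydroxy-2-methoxy-5-prenyl-4-(triisopropylsilyloxy)benzaldehyde, via salicyl alcohol 24 (not isolated)
Conditions: MgCl2, Et3N, (CH2O)n, THF, reflux; aq. NH4Cl
Reagents that add atoms: paraformaldehyde (formaldehyde), C=O
Why: Casnati–Skattebøl ortho-formylation, in which the magnesium phenoxide delivers formaldehyde to the only free ring carbon (C4a, ortho to the OH) and a second formaldehyde oxidises the resulting benzylic alkoxide by hydride transfer, without acid or electrophiles that could touch the prenyl alkene or the silyl ethers.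

Step 12
Reactants: 25 3-[(S)-2-(tert-butyldimethylsilyloxy)-3-methylbutyl]-6-hydroxy-2-methoxy-5-prenyl-4-(triisopropylsilyloxy)benzaldehyde
Product: 26 6-(allyloxy)-3-[(S)-2-(tert-butyldimethylsilyloxy)-3-methylbutyl]-2-methoxy-5-prenyl-4-(triisopropylsilyloxy)benzaldehyde
Conditions: allyl bromide, K2CO3, DMF, rt
Reagents that add atoms: allyl bromide, C=CCBr
Why: Williamson O-allylation masks the acidic salicylaldehyde OH for the Grignard step with a group that zerovalent palladium removes later under neutral conditions in the presence of three silyl ethers.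

Step 13
Reactants: 27 4-hydroxybenzaldehyde
Product: 28 4-(triisopropylsilyloxy)benzaldehyde
Conditions: TIPSCl, imidazole, DMF, rt
Reagents that add atoms: triisopropylsilyl chloride, CC(C)[Si](Cl)(C(C)C)C(C)C
Why: Standard imidazole-mediated silylation of a phenol, the triisopropylsilyl ether being chosen because it withstands borohydride in methanol, Grignard formation and the later amide acetal.

Step 14
Reactants: 28 4-(triisopropylsilyloxy)benzaldehyde
Product: 29 4-(triisopropylsilyloxy)benzyl alcohol
Conditions: NaBH4, MeOH/THF, 0 °C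
Reagents that add atoms: none
Why: Chemoselective borohydride reduction of an aromatic aldehyde to the benzylic alcohol.

Step 15
Reactants: 29 4-(triisopropylsilyloxy)benzyl alcohol
Product: 31 4-(triisopropylsilyloxy)benzyl chloride, via benzyl mesylate 30 (not isolated)
Conditions: MsCl, Et3N, CH2Cl2, 0 °C to rt; used promptly
Reagents that add atoms: methanesulfonyl chloride (supplies the chlorine), CS(=O)(=O)Cl
Why: Mesylation of an electron-rich benzylic alcohol is followed in the same flask by displacement of the mesylate by the chloride ion set free, a standard non-acidic way to para-oxygenated benzyl chlorides.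

Step 16
Reactants: 31 4-(triisopropylsilyloxy)benzyl chloride; 26 6-(allyloxy)-3-[(S)-2-(tert-butyldimethylsilyloxy)-3-methylbutyl]-2-methoxy-5-prenyl-4-(triisopropylsilyloxy)benzaldehyde
Product: 33 1-{6-(allyloxy)-3-[(S)-2-(tert-butyldimethylsilyloxy)-3-methylbutyl]-2-methoxy-5-prenyl-4-(triisopropylsilyloxy)phenyl}-2-[4-(triisopropylsilyloxy)phenyl]ethan-1-ol (epimers at the new carbinol), via benzylmagnesium chloride 32 (not isolated)
Conditions: Mg turnings, Et2O, 0 °C, slow addition of 31; then 26, THF, −78 to 0 °C; aq. NH4Cl
Reagents that add atoms: none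
Why: Grignard addition of a benzylic magnesium chloride to a non-enolisable aromatic aldehyde forms C3–C4, the new carbinol centre arising without control as a mixture of epimers that is removed by oxidation in the next step.

Step 17
Reactants: 33 the epimeric carbinols from step 16
Product: 34 1-{6-(allyloxy)-3-[(S)-2-(tert-butyldimethylsilyloxy)-3-methylbutyl]-2-methoxy-5-prenyl-4-(triisopropylsilyloxy)phenyl}-2-[4-(triisopropylsilyloxy)phenyl]ethan-1-one
Conditions: Dess–Martin periodinane, NaHCO3, CH2Cl2, 0 °C to rt
Reagents that add atoms: none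
Why: Dess–Martin oxidation of a secondary benzylic alcohol to the ketone under buffered conditions erases the uncontrolled carbinol centre and spares the alkenes, the silyl ethers and the electron-rich arene.

Step 18
Reactants: 34 the allyl-protected deoxybenzoin from step 17
Product: 35 1-{3-[(S)-2-(tert-butyldimethylsilyloxy)-3-methylbutyl]-6-hydroxy-2-methoxy-5-prenyl-4-(triisopropylsilyloxy)phenyl}-2-[4-(triisopropylsilyloxy)phenyl]ethan-1-one
Conditions: Pd(PPh3)4 (5 mol %), morpholine, THF, rt
Reagents that add atoms: none
Why: Tsuji–Trost deallylation, in which zerovalent palladium ionises the allyl aryl ether and morpholine captures the allyl fragment, frees the phenol without acid, base or fluoride, while the prenyl group, a simple alkene with no leaving group, is not ionised.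

Step 19
Reactants: 35 the 2-hydroxydeoxybenzoin from step 18
Product: 37 6-[(S)-2-(tert-butyldimethylsilyloxy)-3-methylbutyl]-5-methoxy-8-prenyl-7-(triisopropylsilyloxy)-3-[4-(triisopropylsilyloxy)phenyl]-4H-chromen-4-one, via enaminone 36 (not isolated)
Conditions: Me2NCH(OMe)2, toluene, 80 °C
Reagents that add atoms: N,N-dimethylformamide dimethyl acetal, COC(OC)N(C)C
Why: Classical deoxybenzoin route to isoflavones, in which the amide acetal condenses with the activated CH2 to the enaminone (supplying C2) and the ortho phenol then adds to the enaminone and expels dimethylamine, closing ring C at O1–C2 by 6-endo-trig addition–elimination.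

Step 20
Reactants: 37 the tris-silylated isoflavone from step 19
Product: 38 7-hydroxy-3-(4-hydroxyphenyl)-6-[(S)-2-hydroxy-3-methylbutyl]-5-methoxy-8-prenyl-4H-chromen-4-one (CNP0323282.1)
Conditions: TBAF, AcOH (1:1), THF, 0 °C to rt
Reagents that add atoms: none
Why: Fluoride cleaves the two aryl triisopropylsilyl ethers and the secondary alkyl tert-butyldimethylsilyl ether, acetic acid buffering the phenoxides so that the chromone ring and the ortho-prenyl phenol are not exposed to strong base, and the stereocentre is not touched.

**Compound list**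

1 | L-valine | CC(C)[C@H](N)C(=O)O | starting material
2 | (S)-2-chloro-3-methylbutanoic acid | CC(C)[C@H](Cl)C(=O)O | intermediate
3 | (S)-2-chloro-3-methylbutan-1-ol | CC(C)[C@H](Cl)CO | intermediate
4 | (R)-2-isopropyloxirane | CC(C)[C@@H]1CO1 | intermediate
5 | chloroacetaldehyde dimethyl acetal | COC(CCl)OC | starting material
6 | sodium methoxyacetylide (formed in the flask) | COC#C[Na] | intermediate
7 | (S)-1-methoxy-5-methylhex-1-yn-4-ol | COC#CC[C@H](O)C(C)C | intermediate
8 | (S)-4-(tert-butyldimethylsilyloxy)-1-methoxy-5-methylhex-1-yne | COC#CC[C@H](O[Si](C)(C)C(C)(C)C)C(C)C | intermediate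
9 | trichloroacetyl chloride | ClC(Cl)(Cl)C(Cl)=O | starting material
10 | dichloroketene (formed in the flask) | ClC(Cl)=C=O | intermediate
11 | 4,4-dichloro-3-methoxy-2-[(S)-2-(tert-butyldimethylsilyloxy)-3-methylbutyl]cyclobut-2-en-1-one | COC1=C(C[C@H](O[Si](C)(C)C(C)(C)C)C(C)C)C(=O)C1(Cl)Cl | intermediate
12 | 3-methoxy-2-[(S)-2-(tert-butyldimethylsilyloxy)-3-methylbutyl]cyclobut-2-en-1-one | COC1=C(C[C@H](O[Si](C)(C)C(C)(C)C)C(C)C)C(=O)C1 | intermediate
13 | prenyl bromide (1-bromo-3-methylbut-2-ene) | CC(C)=CCBr | starting material
14 | ethynylmagnesium bromide | C#C[Mg]Br | starting material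
15 | 5-methylhex-4-en-1-yne | C#CCC=C(C)C | intermediate
16 | lithium 5-methylhex-4-en-1-yn-1-ide, the lithium acetylide (formed in the flask) | [Li]C#CCC=C(C)C | intermediate
17 | lithium 5-methylhex-4-en-1-yn-1-olate, the lithium ynolate (formed in the flask) | [Li]OC#CCC=C(C)C | intermediate
18 | triisopropyl[(5-methylhex-4-en-1-yn-1-yl)oxy]silane | CC(C)=CCC#CO[Si](C(C)C)(C(C)C)C(C)C | intermediate
19 | vinylketene: 3-methoxy-2-[(S)-2-(tert-butyldimethylsilyloxy)-3-methylbutyl]buta-1,3-dien-1-one (formed in the flask) | C=C(OC)C(C[C@H](O[Si](C)(C)C(C)(C)C)C(C)C)=C=O | intermediate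
20 | vinylcyclobutenone: 4-(1-methoxyvinyl)-4-[(S)-2-(tert-butyldimethylsilyloxy)-3-methylbutyl]-2-prenyl-3-(triisopropylsilyloxy)cyclobut-2-en-1-one, both configurations at C4 (formed in the flask) | C=C(OC)C1(C[C@H](O[Si](C)(C)C(C)(C)C)C(C)C)C(=O)C(CC=C(C)C)=C1O[Si](C(C)C)(C(C)C)C(C)C | intermediate
21 | dienylketene: 5-methoxy-4-[(S)-2-(tert-butyldimethylsilyloxy)-3-methylbutyl]-2-prenyl-3-(triisopropylsilyloxy)hexa-1,3,5-trien-1-one, ketene and methoxyvinyl cis (formed in the flask) | O=C=C(CC=C(C)C)/C(O[Si](C(C)C)(C(C)C)C(C)C)=C(\C(OC)=C)C[C@H](O[Si](C)(C)C(C)(C)C)C(C)C | intermediate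
22 | cyclohexadienone: 5-methoxy-4-[(S)-2-(tert-butyldimethylsilyloxy)-3-methylbutyl]-2-prenyl-3-(triisopropylsilyloxy)cyclohexa-2,4-dien-1-one (formed in the flask) | O=C1CC(OC)=C(C[C@H](O[Si](C)(C)C(C)(C)C)C(C)C)C(O[Si](C(C)C)(C(C)C)C(C)C)=C1CC=C(C)C | intermediate
23 | 4-[(S)-2-(tert-butyldimethylsilyloxy)-3-methylbutyl]-5-methoxy-2-prenyl-3-(triisopropylsilyloxy)phenol | Oc1cc(OC)c(C[C@H](O[Si](C)(C)C(C)(C)C)C(C)C)c(O[Si](C(C)C)(C(C)C)C(C)C)c1CC=C(C)C | intermediate
24 | salicyl alcohol: 2-(hydroxymethyl)-4-[(S)-2-(tert-butyldimethylsilyloxy)-3-methylbutyl]-3-methoxy-6-prenyl-5-(triisopropylsilyloxy)phenol (formed in the flask) | OCc1c(OC)c(C[C@H](O[Si](C)(C)C(C)(C)C)C(C)C)c(O[Si](C(C)C)(C(C)C)C(C)C)c(CC=C(C)C)c1O | intermediate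
25 | 3-[(S)-2-(tert-butyldimethylsilyloxy)-3-methylbutyl]-6-hydroxy-2-methoxy-5-prenyl-4-(triisopropylsilyloxy)benzaldehyde | O=Cc1c(OC)c(C[C@H](O[Si](C)(C)C(C)(C)C)C(C)C)c(O[Si](C(C)C)(C(C)C)C(C)C)c(CC=C(C)C)c1O | intermediate
26 | 6-(allyloxy)-3-[(S)-2-(tert-butyldimethylsilyloxy)-3-methylbutyl]-2-methoxy-5-prenyl-4-(triisopropylsilyloxy)benzaldehyde | O=Cc1c(OC)c(C[C@H](O[Si](C)(C)C(C)(C)C)C(C)C)c(O[Si](C(C)C)(C(C)C)C(C)C)c(CC=C(C)C)c1OCC=C | intermediate
27 | 4-hydroxybenzaldehyde | O=Cc1ccc(O)cc1 | starting material
28 | 4-(triisopropylsilyloxy)benzaldehyde | O=Cc1ccc(O[Si](C(C)C)(C(C)C)C(C)C)cc1 | intermediate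
29 | 4-(triisopropylsilyloxy)benzyl alcohol | OCc1ccc(O[Si](C(C)C)(C(C)C)C(C)C)cc1 | intermediate
30 | 4-(triisopropylsilyloxy)benzyl methanesulfonate (formed in the flask) | CS(=O)(=O)OCc1ccc(O[Si](C(C)C)(C(C)C)C(C)C)cc1 | intermediate
31 | 4-(triisopropylsilyloxy)benzyl chloride | ClCc1ccc(O[Si](C(C)C)(C(C)C)C(C)C)cc1 | intermediate
32 | [4-(triisopropylsilyloxy)benzyl]magnesium chloride (formed in the flask) | Cl[Mg]Cc1ccc(O[Si](C(C)C)(C(C)C)C(C)C)cc1 | intermediate
33 | 1-{6-(allyloxy)-3-[(S)-2-(tert-butyldimethylsilyloxy)-3-methylbutyl]-2-methoxy-5-prenyl-4-(triisopropylsilyloxy)phenyl}-2-[4-(triisopropylsilyloxy)phenyl]ethan-1-ol, both epimers at C1 | OC(Cc1ccc(O[Si](C(C)C)(C(C)C)C(C)C)cc1)c1c(OC)c(C[C@H](O[Si](C)(C)C(C)(C)C)C(C)C)c(O[Si](C(C)C)(C(C)C)C(C)C)c(CC=C(C)C)c1OCC=C | intermediate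
34 | 1-{6-(allyloxy)-3-[(S)-2-(tert-butyldimethylsilyloxy)-3-methylbutyl]-2-methoxy-5-prenyl-4-(triisopropylsilyloxy)phenyl}-2-[4-(triisopropylsilyloxy)phenyl]ethan-1-one | O=C(Cc1ccc(O[Si](C(C)C)(C(C)C)C(C)C)cc1)c1c(OC)c(C[C@H](O[Si](C)(C)C(C)(C)C)C(C)C)c(O[Si](C(C)C)(C(C)C)C(C)C)c(CC=C(C)C)c1OCC=C | intermediate
35 | 1-{3-[(S)-2-(tert-butyldimethylsilyloxy)-3-methylbutyl]-6-hydroxy-2-methoxy-5-prenyl-4-(triisopropylsilyloxy)phenyl}-2-[4-(triisopropylsilyloxy)phenyl]ethan-1-one | O=C(Cc1ccc(O[Si](C(C)C)(C(C)C)C(C)C)cc1)c1c(OC)c(C[C@H](O[Si](C)(C)C(C)(C)C)C(C)C)c(O[Si](C(C)C)(C(C)C)C(C)C)c(CC=C(C)C)c1O | intermediate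
36 | enaminone: 3-(dimethylamino)-1-{3-[(S)-2-(tert-butyldimethylsilyloxy)-3-methylbutyl]-6-hydroxy-2-methoxy-5-prenyl-4-(triisopropylsilyloxy)phenyl}-2-[4-(triisopropylsilyloxy)phenyl]prop-2-en-1-one (formed in the flask) | CN(C)C=C(c1ccc(O[Si](C(C)C)(C(C)C)C(C)C)cc1)C(=O)c1c(OC)c(C[C@H](O[Si](C)(C)C(C)(C)C)C(C)C)c(O[Si](C(C)C)(C(C)C)C(C)C)c(CC=C(C)C)c1O | intermediate
37 | 6-[(S)-2-(tert-butyldimethylsilyloxy)-3-methylbutyl]-5-methoxy-8-prenyl-7-(triisopropylsilyloxy)-3-[4-(triisopropylsilyloxy)phenyl]-4H-chromen-4-one | COc1c(C[C@H](O[Si](C)(C)C(C)(C)C)C(C)C)c(O[Si](C(C)C)(C(C)C)C(C)C)c(CC=C(C)C)c2occ(-c3ccc(O[Si](C(C)C)(C(C)C)C(C)C)cc3)c(=O)c12 | intermediate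
38 | 7-hydroxy-3-(4-hydroxyphenyl)-6-[(S)-2-hydroxy-3-methylbutyl]-5-methoxy-8-prenyl-4H-chromen-4-one (CNP0323282.1) | COc1c(C[C@H](O)C(C)C)c(O)c(CC=C(C)C)c2occ(-c3ccc(O)cc3)c(=O)c12 | target

**Step count and risks**

Total step count: 20. Longest linear sequence: 15 steps (steps 1 to 7, 10 to 12 and 16 to 20, from L-valine).

Steps most likely to fail:

Step 10. The vinylogous-ester cyclobutenone may open only at temperatures at which the siloxyalkyne rearranges by 1,3-silyl shift to a silylketene, and the vinylketene that does form may be intercepted by the product phenol instead of the alkyne. The fallback generates the vinylketene photochemically instead of thermally. A solution of 12 and 18 would be irradiated at ambient temperature (medium-pressure Hg lamp, Pyrex filter, continuous flow through FEP tubing), which triggers the 4π ring opening without heat. The photolysate would then be warmed briefly in toluene to complete the second ring opening and the 6π closure. This photochemical variant of the cyclobutenone benzannulation is known; it sets out from 12 (with 18), returns to the route at 23 and makes no new compound (F0).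

Step 4. Ring opening of the branched, volatile epoxide by the sodium acetylide may be slow in the presence of methoxide and traces of amide, so that the epoxide is diverted by these nucleophiles or lost by evaporation. The fallback uses an amine-free lithium acetylide and Lewis-acid activation of the epoxide. Trichloroethylene and NaOMe would give (E)-1,2-dichloro-1-methoxyethene F1. n-BuLi (2 equiv, THF, −78 °C) would convert it by elimination and chlorine–lithium exchange into lithium methoxyacetylide F2, which would open 4 at its CH2 group in the presence of BF3·OEt2 at −78 °C (Yamaguchi–Hirao alkynylation). This sets out from 4 and returns to the route at 7.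

Step 16. Wurtz-type homocoupling may compete during formation of the electron-rich benzylic Grignard reagent, and the reagent may attack the hindered, di-ortho-substituted aldehyde through its ortho carbon. The fallback replaces the Grignard reagent by the benzylic organozinc. LiCl-mediated insertion of zinc dust into 31 (THF, rt) would give [4-(triisopropylsilyloxy)benzyl]zinc chloride F3 without homocoupling. MgCl2-promoted addition of this reagent to aldehyde 26 would then give the carbinol. This sets out from 31 and returns to the route at 33.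

**Further compounds**

F0 | step 10 | none | none
F1 | step 4 | (E)-1,2-dichloro-1-methoxyethene | CO/C(Cl)=C\Cl
F2 | step 4 | lithium methoxyacetylide | COC#C[Li]
F3 | step 16 | [4-(triisopropylsilyloxy)benzyl]zinc chloride | Cl[Zn]Cc1ccc(O[Si](C(C)C)(C(C)C)C(C)C)cc1
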